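## Analysis of the target

Licoleafol is a (2S)-flavanone: a chroman-4-one (rings A and C) with a 3,4-dihydroxyphenyl ring B on C2, hydroxyls on C5 and C7, and an (E)-4-hydroxy-3-methylbut-2-enyl chain on C8. The only stereocentre is C2 (S; O1 > C1' > C3 > H). The only other stereo-element is the E trisubstituted olefin of the chain, which is too remote to interact with C2, so each must be set on its own. C2 is benzylic, β to the ketone and conjugated with the 4'-oxygen. Base erases it through retro-oxa-Michael opening to the 2'-hydroxychalcone, and strong acid through ionisation of C2–O1, so it should be made late and kept away from both. The chain carries a primary allylic alcohol next to the C7 oxygen; acid can ionise it or close a ring onto O7, and hydrogenolysis is excluded. Four phenols, two of them an oxidisable catechol, must be masked and released mildly. The real difficulty is ring A, a pentasubstituted benzene with oxygens on C8a, C7 and C5 and the chain on C8: in a phloroglucinol ketone the two hydroxyls ortho to the acyl group are nearly equivalent, so alkylation or ring closure gives C6/C8 mixtures. The strategy rests on the sequence C8a(O)–C8(chain)–C7(O)–C6(H)–C5(O)–C4a. The chain carbon lies between two oxygenated carbons and para to C5, so only the C5 oxygen has to be told apart, and a benzannulation that takes C8a, C4a, C5 and C6 from a vinylketene and C8 and C7 from an ynol ether writes this pattern directly.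

## Retrosynthetic reasoning

Abbreviations: TBS = tert-butyldimethylsilyl, TIPS = triisopropylsilyl.

Licoleafol 27 is traced to the fully silylated flavanone 26. All five hydroxyls are then freed in one buffered desilylation, a step that is neither basic enough to open ring C nor acidic enough to ionise the allylic alcohol.

In 26 the C2–C1' bond is cut, giving chromone 21 and arylboronic acid 25. This sets the only stereocentre last, by catalyst control on a flat substrate, with ring C already closed. The regiochemistry of ring closure is therefore decided before any stereochemistry exists. Boronic acid 25 goes back through bromide 23 to 4-bromocatechol 22.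

Chromone 21 is the silyl ether of 5-hydroxychromone 20, which comes from 5-ethoxychromone 19 by chelation-controlled dealkylation. The ethyl ether is removed here and not at the flavanone stage because the Lewis acid it needs would activate C2–O1 of a flavanone. On 19 there is no stereocentre to lose, and the pyranone carbonyl and O5 bind the boron reagent as a six-membered chelate. The hydroxyl is silylated again because a free peri-hydroxy ketone would bind the rhodium catalyst of the next step.

Chromone 19 is opened at O1–C2 and C2–C3 to acetophenone 17, C2 coming from a formamide acetal. Ketone 17 is cut at C3–C4 to aldehyde 15 (through carbinol 16), and 15 at C4a–C4 to phenol 14. A phenoxide-directed formylation is chosen over Friedel–Crafts acylation because it reaches only the position ortho to the free hydroxyl. In 14 that is the future C4a, and the hydroxyl itself becomes O1.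

Phenol 14 is the key disconnection: bonds C8a–C8 and C6–C7 are cut, giving siloxyalkyne 8 and cyclobutenone 9. Cutting here builds ring A from open-chain partners with the chain already on C8 and the three oxygens differentiated as free hydroxyl (C8a), silyl ether (C7) and ethyl ether (C5). The forward reaction passes through vinylketene 10, cyclobutenone 11, dienylketene 12 and dienone 13, and must join the chain-bearing alkyne carbon to the ketene carbon.

Siloxyalkyne 8 comes from terminal alkyne 5 by oxygenation of its acetylide 6 and O-silylation of ynolate 7. Alkyne 5 is cut at the propargylic C–C bond to allylic chloride 3 and ethynyl Grignard 4. Chloride 3 is the silyl ether of chlorohydrin 2, which derives from vinyl epoxide 1 by conjugate opening; this step sets the E olefin.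

## Alternatives that were turned down

Alternative 1: The C2–C3 bond is cut while O1–C2 is kept inside a cyclic mixed acetal. A chiral Brønsted acid would ionise the acetal C–O bond of the racemic enol acetal A2. The freed enol carbon would then return to the aryloxy oxocarbenium carbon, an O-to-C shift of the Petasis–Ferrier type, to give the per-silylated flavanone A1.
- For: C2–C3, ring C and the stereocentre come in one metal-free catalytic step. Both enantiomers of A2 pass through the same achiral ion pair, so A2 may be racemic. A1 needs the same single desilylation as 26. Counted from a finished ring A, this endgame is at least as short as the chosen one, and on that point it is the stronger plan.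
- Against: A2 has to be built on a ring A in which the oxygen next to the chain is already distinguished from O5, so the hard problem is untouched. The cation is stabilised by O1 and by a para-silyloxyaryl group and is long-lived, so the ion pair is loose and face control by the chiral anion is doubtful. The acid also threatens the exocyclic enol ether, the aryl silyl ethers and the electron-rich C6, which can trap the cation.
- Comparison: the chosen route spends more steps on ring C, but it solves ring A and sets C2 by a conjugate arylation of a reaction class that is established on chromones.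

Alternative 2: Bonds C8a–O1 and C4a–C4 are cut. Fluoride would release the C4a–C8a aryne from silyl triflate A4. The hydroxyl of hydroxy ester A5 would add at C8a, and the aryl anion at C4a would acylate on the ester to give flavanone A3.
- For: the stereocentre is bought in with A5, which is available by reliable asymmetric reduction or aldol chemistry. No late asymmetric catalysis on a complex substrate is needed; here the alternative is stronger. The C5 alkoxy group also steers the nucleophile to the distal aryne carbon C8a, as required.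
- Against: A4 is harder to make than phenol 14. It needs the same oxygen differentiation on ring A, plus an ortho silyl group and a triflate placed next to the chain. Addition at C8a is retarded by the flanking chain. The alkoxide of A5 can undergo retro-aldol cleavage or dehydration to the cinnamate under the basic fluoride conditions, which costs material and enantiopurity. The aryl anion can be quenched by the acidic α-hydrogens before it reaches the ester. The acetal protecting groups of A3 must come off with acid, which endangers the allylic alcohol.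
- Comparison: the chosen route accepts a late asymmetric step and gets in return a ring A made in one step and a fluoride-only deprotection.

Alternative 3: Bonds O1–C2 and C3–C4 are cut. Salicylaldehyde A7, an orthoformate and a chiral Brønsted acid would form an alkoxy ortho-quinone methide, which would add styrene A8 in a [4+2] cycloaddition to give the 2,4-cis-4-methoxyflavan A6.
- For: this is the most convergent plan. Two simple partners give ring C and C2 in one step, A8 is trivial to make, and no enolisable ketone is present while the stereocentre forms.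
- Against: A7 presupposes the ring A solution. It is a close relative of aldehyde 15, so this alternative is only another endgame for the same problem. A6 has the wrong oxidation level at C4, and unmasking and oxidising a benzylic ether on a trioxygenated ring invites ionisation and elimination to the flav-3-ene; this costs at least two more steps. The electron-rich styrene A8 can oligomerise under acid. The quinone methide carries three donor oxygens and is weakly electrophilic and loosely bound to the chiral anion.
- Comparison: the chosen route closes ring C at the correct oxidation level and keeps acid away from the finished skeleton.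

Key step: step 5

Assumption: the sense of induction in step 14 is assigned by analogy with the addition to cyclohex-2-enone; if it proved opposite, the (R)-ligand would be used without other change.

## Route

Step 1
Reactants: 1 2-methyl-2-vinyloxirane
Product: 2 (E)-4-chloro-2-methylbut-2-en-1-ol
Conditions: TiCl4, CH2Cl2, –85 °C; then H2O
Reagents that add atoms: titanium tetrachloride, Cl[Ti](Cl)(Cl)Cl
Why: Lewis acid-promoted conjugate (SN2') opening of a vinyl epoxide by chloride is a known route to this chlorohydrin; the E olefin should predominate because the reacting conformer places the small methyl group, not the titanium-bound CH2O unit, syn to the vinyl terminus.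

Step 2
Reactants: 2 (E)-4-chloro-2-methylbut-2-en-1-ol
Product: 3 tert-butyl{[(E)-4-chloro-2-methylbut-2-enyl]oxy}dimethylsilane
Conditions: t-BuMe2SiCl, imidazole, CH2Cl2, 0 °C
Reagents that add atoms: tert-butyldimethylsilyl chloride, CC(C)(C)[Si](C)(C)Cl
Why: Standard silylation of a primary alcohol; the low temperature and non-polar solvent keep the allylic chloride from being displaced.

Step 3
Reactants: 3 tert-butyl{[(E)-4-chloro-2-methylbut-2-enyl]oxy}dimethylsilane; 4 ethynylmagnesium bromide
Product: 5 (E)-6-(TBSO)-5-methylhex-4-en-1-yne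
Conditions: CuI (10 mol%), THF, 0 → 45 °C
Reagents that add atoms: none
Why: Copper-catalysed coupling of an alkynyl Grignard reagent with a primary allylic halide gives the skipped enyne by direct substitution; attack at the γ-carbon would create a quaternary centre and is disfavoured, so the E olefin is kept.

Step 4
Reactants: 5 (E)-6-(TBSO)-5-methylhex-4-en-1-yne
Product: 8 (E)-6-(TBSO)-5-methyl-1-(TIPSO)hex-4-en-1-yne, via lithium acetylide 6 (not isolated), via lithium ynolate 7 (not isolated)
Conditions: n-BuLi, THF, –78 °C; t-BuOOLi (from t-BuOOH and LiN(SiMe3)2), –78 → 0 °C; i-Pr3SiOTf, –78 → 0 °C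
Reagents that add atoms: tert-butyl hydroperoxide, CC(C)(C)OO; triisopropylsilyl triflate, CC(C)[Si](OS(=O)(=O)C(F)(F)F)(C(C)C)C(C)C
Why: Lithium tert-butyl peroxide transfers oxygen to the acetylide 6 (oxenoid oxidation) to give ynolate 7, which the hard silyl triflate traps on oxygen; this one-pot sequence is the usual access to triisopropylsilyl ynol ethers from terminal alkynes.

Step 5
Reactants: 8 (E)-6-(TBSO)-5-methyl-1-(TIPSO)hex-4-en-1-yne; 9 3-ethoxycyclobut-2-en-1-one
Product: 14 2-[(E)-4-(TBSO)-3-methylbut-2-enyl]-5-ethoxy-3-(TIPSO)phenol, via vinylketene 10 (not isolated), via 4-vinylcyclobutenone 11 (not isolated), via dienylketene 12 (not isolated), via cyclohexadienone 13 (not isolated)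
Conditions: PhMe, 80 → 110 °C
Reagents that add atoms: none
Why: Heating opens the vinylogous ester 9 by 4π electrocyclic ring opening to vinylketene 10, whose ketene C=C bond undergoes a regioselective [2+2] cycloaddition with the electron-rich siloxyalkyne 8 to give 4-vinylcyclobutenone 11. A second 4π opening gives dienylketene 12, which closes ring A by a thermal disrotatory 6π electrocyclisation between the ketene carbon and the terminal CH2 (the future C8a–C4a bond) to cyclohexadienone 13, and this tautomerises to phenol 14. The closest known reaction type is the Danheiser benzannulation of cyclobutenones with trialkylsilyloxyalkynes, which gives resorcinol monosilyl ethers; here a 3-alkoxycyclobutenone is the ketene source. The two bonds between the partners, C8a–C8 and C6–C7, are made in the [2+2] step, and its regiochemistry is fixed by the polarisation of the ynol ether: the carbon bearing the chain is the nucleophilic one and bonds to the electrophilic ketene carbon, so the chain must end up between the phenol and the siloxy group. No stereocentre is formed, and the E olefin of the chain is a spectator because a ketene adds to an ynol ether far faster than to an unactivated trisubstituted alkene. Only the isomer of 12 with the ketene and vinyl units cis on the central double bond can cyclise, and since the opening of 11 is reversible the other isomer is returned. The step needs 10 to react with 8 rather than with itself, which is helped by its slow thermal release into a concentrated solution of the alkyne. The ethoxy group rides through unchanged and marks the C5 oxygen, while the ketene oxygen emerges as the free phenol that becomes O1.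

Step 6
Reactants: 14 2-[(E)-4-(TBSO)-3-methylbut-2-enyl]-5-ethoxy-3-(TIPSO)phenol
Product: 15 3-[(E)-4-(TBSO)-3-methylbut-2-enyl]-6-ethoxy-2-hydroxy-4-(TIPSO)benzaldehyde
Conditions: MgCl2, Et3N, (CH2O)n, THF, reflux
Reagents that add atoms: paraformaldehyde (as formaldehyde), C=O
Why: Magnesium phenoxide-directed ortho-formylation (Casnati–Skattebøl) delivers formaldehyde within the chelate to the only free ortho position, the future C4a, and a second equivalent of formaldehyde oxidises the hydroxymethyl intermediate; the position between the two ether oxygens is not ortho to the phenoxide and is not reached.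

Step 7
Reactants: 15 3-[(E)-4-(TBSO)-3-methylbut-2-enyl]-6-ethoxy-2-hydroxy-4-(TIPSO)benzaldehyde
Product: 16 2-[(E)-4-(TBSO)-3-methylbut-2-enyl]-5-ethoxy-6-(1-hydroxyethyl)-3-(TIPSO)phenol (racemic)
Conditions: MeMgBr, THF, –78 → 0 °C; then H2O
Reagents that add atoms: methylmagnesium bromide, C[Mg]Br
Why: Grignard addition to the aldehyde after deprotonation of the phenol by the first equivalent; the electron-rich benzylic alcohol ionises easily and is taken on crude.

Step 8
Reactants: 16 2-[(E)-4-(TBSO)-3-methylbut-2-enyl]-5-ethoxy-6-(1-hydroxyethyl)-3-(TIPSO)phenol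
Product: 17 1-{3-[(E)-4-(TBSO)-3-methylbut-2-enyl]-6-ethoxy-2-hydroxy-4-(TIPSO)phenyl}ethan-1-one
Conditions: MnO2, CH2Cl2, rt
Reagents that add atoms: none
Why: MnO2 oxidises benzylic alcohols selectively and should leave the silyl ethers, the olefin and the hydrogen-bonded phenol untouched.

Step 9
Reactants: 17 1-{3-[(E)-4-(TBSO)-3-methylbut-2-enyl]-6-ethoxy-2-hydroxy-4-(TIPSO)phenyl}ethan-1-one
Product: 19 8-[(E)-4-(TBSO)-3-methylbut-2-enyl]-5-ethoxy-7-(TIPSO)-4H-chromen-4-one, via enaminone 18 (not isolated)
Conditions: Me2NCH(OMe)2, PhMe, 90 °C; then AcOH, 60 °C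
Reagents that add atoms: N,N-dimethylformamide dimethyl acetal, COC(OC)N(C)C
Why: Condensation of the methyl ketone with the amide acetal gives enaminone 18, and acid-promoted conjugate addition of the ortho hydroxyl with loss of dimethylamine closes the pyranone (standard chromone synthesis); only the oxygen next to the chain is free, so it alone can become O1.

Step 10
Reactants: 19 8-[(E)-4-(TBSO)-3-methylbut-2-enyl]-5-ethoxy-7-(TIPSO)-4H-chromen-4-one
Product: 20 8-[(E)-4-(TBSO)-3-methylbut-2-enyl]-5-hydroxy-7-(TIPSO)-4H-chromen-4-one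
Conditions: BCl3, n-Bu4NI, CH2Cl2, –78 → 0 °C; then H2O
Reagents that add atoms: none
Why: The pyranone carbonyl and the peri ethoxy oxygen bind boron as a six-membered chelate that activates only the O5–ethyl bond, and iodide removes the ethyl group by SN2 at low temperature (chelation-controlled dealkylation of peri-alkoxy ketones); the bulky, weakly basic silyl ethers should not compete for the Lewis acid, and no stereocentre is present yet.

Step 11
Reactants: 20 8-[(E)-4-(TBSO)-3-methylbut-2-enyl]-5-hydroxy-7-(TIPSO)-4H-chromen-4-one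
Product: 21 8-[(E)-4-(TBSO)-3-methylbut-2-enyl]-5-(TBSO)-7-(TIPSO)-4H-chromen-4-one
Conditions: t-BuMe2SiOTf, 2,6-lutidine, CH2Cl2, 0 °C
Reagents that add atoms: tert-butyldimethylsilyl triflate, CC(C)(C)[Si](C)(C)OS(=O)(=O)C(F)(F)F
Why: A silyl triflate with a hindered pyridine base silylates the hydrogen-bonded peri hydroxyl, which would otherwise bind the rhodium catalyst as a ketophenolate; a primary alcohol set free in step 10 would be silylated again in the same operation.

Step 12
Reactants: 22 4-bromobenzene-1,2-diol
Product: 23 4-bromo-1,2-bis(TBSO)benzene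
Conditions: t-BuMe2SiCl, imidazole, DMF, rt
Reagents that add atoms: tert-butyldimethylsilyl chloride, CC(C)(C)[Si](C)(C)Cl
Why: Standard bis-silylation of a catechol.

Step 13
Reactants: 23 4-bromo-1,2-bis(TBSO)benzene
Product: 25 [3,4-bis(TBSO)phenyl]boronic acid, via aryllithium 24 (not isolated)
Conditions: n-BuLi, THF, –78 °C; B(Oi-Pr)3, –78 °C → rt; then 1 M HCl, 0 °C
Reagents that add atoms: triisopropyl borate, CC(C)OB(OC(C)C)OC(C)C; water, O
Why: Bromine–lithium exchange followed by borylation and mild hydrolysis; the lithium sits meta and para to the silyloxy groups, so no silyl migration from oxygen to carbon can occur.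

Step 14
Reactants: 21 8-[(E)-4-(TBSO)-3-methylbut-2-enyl]-5-(TBSO)-7-(TIPSO)-4H-chromen-4-one; 25 [3,4-bis(TBSO)phenyl]boronic acid
Product: 26 (2S)-2-[3,4-bis(TBSO)phenyl]-8-[(E)-4-(TBSO)-3-methylbut-2-enyl]-5-(TBSO)-7-(TIPSO)chroman-4-one
Conditions: [Rh(OH)(L)]2 (3 mol% Rh; L = (S)-2,2'-bis[bis(3,4,5-trifluorophenyl)phosphino]-6,6'-dimethoxy-1,1'-biphenyl), CH2Cl2/H2O, 40 °C
Reagents that add atoms: none
Why: Rhodium-catalysed asymmetric 1,4-addition of an arylboronic acid to a chromone (Hayashi–Miyaura type): transmetalation gives an aryl–rhodium species, the C2=C3 bond inserts and water protonates the rhodium enolate. The C2-symmetric bisphosphine differentiates the two faces of C2, and the (S)-ligand is expected to give 2S, the sense in which (S)-biaryl bisphosphines give (S)-3-arylcyclohexanones. The base-free medium and the electron-poor ligand should suppress opening of the rhodium enolate to the chalcone.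

Step 15
Reactants: 26 (2S)-2-[3,4-bis(TBSO)phenyl]-8-[(E)-4-(TBSO)-3-methylbut-2-enyl]-5-(TBSO)-7-(TIPSO)chroman-4-one
Product: 27 licoleafol, (2S)-2-(3,4-dihydroxyphenyl)-5,7-dihydroxy-8-[(E)-4-hydroxy-3-methylbut-2-enyl]chroman-4-one
Conditions: n-Bu4NF, AcOH, THF, 0 °C → rt
Reagents that add atoms: none
Why: Buffered fluoride should remove the four aryl silyl ethers and the primary allylic silyl ether; acetic acid keeps the medium non-basic, so ring C should not open to the chalcone and C2 should keep its configuration.

## Compound list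

1 | 2-methyl-2-vinyloxirane (racemic) | C=CC1(C)CO1 | starting material
2 | (E)-4-chloro-2-methylbut-2-en-1-ol | C/C(=C\CCl)CO | intermediate
3 | tert-butyl{[(E)-4-chloro-2-methylbut-2-enyl]oxy}dimethylsilane | C/C(=C\CCl)CO[Si](C)(C)C(C)(C)C | intermediate
4 | ethynylmagnesium bromide | C#C[Mg]Br | starting material
5 | (E)-6-(tert-butyldimethylsilyloxy)-5-methylhex-4-en-1-yne | C/C(=C\CC#C)CO[Si](C)(C)C(C)(C)C | intermediate
6 | [(E)-6-(tert-butyldimethylsilyloxy)-5-methylhex-4-en-1-ynyl]lithium (lithium acetylide) | C/C(=C\CC#C[Li])CO[Si](C)(C)C(C)(C)C | intermediate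
7 | lithium (E)-6-(tert-butyldimethylsilyloxy)-5-methylhex-4-en-1-yn-1-olate (lithium ynolate) | C/C(=C\CC#CO[Li])CO[Si](C)(C)C(C)(C)C | intermediate
8 | (E)-6-(tert-butyldimethylsilyloxy)-5-methyl-1-(triisopropylsilyloxy)hex-4-en-1-yne | C/C(=C\CC#CO[Si](C(C)C)(C(C)C)C(C)C)CO[Si](C)(C)C(C)(C)C | intermediate
9 | 3-ethoxycyclobut-2-en-1-one | CCOC1=CC(=O)C1 | starting material
10 | 3-ethoxybuta-1,3-dien-1-one (vinylketene) | C=C(OCC)C=C=O | intermediate
11 | 2-[(E)-4-(tert-butyldimethylsilyloxy)-3-methylbut-2-enyl]-4-(1-ethoxyvinyl)-3-(triisopropylsilyloxy)cyclobut-2-en-1-one (racemic) | C/C(=C\CC1=C(O[Si](C(C)C)(C(C)C)C(C)C)C(C(=C)OCC)C1=O)CO[Si](C)(C)C(C)(C)C | intermediate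
12 | (3E)-2-[(E)-4-(tert-butyldimethylsilyloxy)-3-methylbut-2-enyl]-5-ethoxy-3-(triisopropylsilyloxy)hexa-1,3,5-trien-1-one (dienylketene; chain carbons C2 and C5 cis) | C/C(=C\CC(=C=O)/C(O[Si](C(C)C)(C(C)C)C(C)C)=C\C(=C)OCC)CO[Si](C)(C)C(C)(C)C | intermediate
13 | 2-[(E)-4-(tert-butyldimethylsilyloxy)-3-methylbut-2-enyl]-5-ethoxy-3-(triisopropylsilyloxy)cyclohexa-2,4-dien-1-one | C/C(=C\CC1=C(O[Si](C(C)C)(C(C)C)C(C)C)C=C(OCC)CC1=O)CO[Si](C)(C)C(C)(C)C | intermediate
14 | 2-[(E)-4-(tert-butyldimethylsilyloxy)-3-methylbut-2-enyl]-5-ethoxy-3-(triisopropylsilyloxy)phenol | C/C(=C\Cc1c(O)cc(OCC)cc1O[Si](C(C)C)(C(C)C)C(C)C)CO[Si](C)(C)C(C)(C)C | intermediate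
15 | 3-[(E)-4-(tert-butyldimethylsilyloxy)-3-methylbut-2-enyl]-6-ethoxy-2-hydroxy-4-(triisopropylsilyloxy)benzaldehyde | C/C(=C\Cc1c(O)c(C=O)c(OCC)cc1O[Si](C(C)C)(C(C)C)C(C)C)CO[Si](C)(C)C(C)(C)C | intermediate
16 | 2-[(E)-4-(tert-butyldimethylsilyloxy)-3-methylbut-2-enyl]-5-ethoxy-6-(1-hydroxyethyl)-3-(triisopropylsilyloxy)phenol (racemic) | C/C(=C\Cc1c(O)c(C(C)O)c(OCC)cc1O[Si](C(C)C)(C(C)C)C(C)C)CO[Si](C)(C)C(C)(C)C | intermediate
17 | 1-{3-[(E)-4-(tert-butyldimethylsilyloxy)-3-methylbut-2-enyl]-6-ethoxy-2-hydroxy-4-(triisopropylsilyloxy)phenyl}ethan-1-one | C/C(=C\Cc1c(O)c(C(C)=O)c(OCC)cc1O[Si](C(C)C)(C(C)C)C(C)C)CO[Si](C)(C)C(C)(C)C | intermediate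
18 | (E)-1-{3-[(E)-4-(tert-butyldimethylsilyloxy)-3-methylbut-2-enyl]-6-ethoxy-2-hydroxy-4-(triisopropylsilyloxy)phenyl}-3-(dimethylamino)prop-2-en-1-one (enaminone) | C/C(=C\Cc1c(O)c(C(=O)/C=C/N(C)C)c(OCC)cc1O[Si](C(C)C)(C(C)C)C(C)C)CO[Si](C)(C)C(C)(C)C | intermediate
19 | 8-[(E)-4-(tert-butyldimethylsilyloxy)-3-methylbut-2-enyl]-5-ethoxy-7-(triisopropylsilyloxy)-4H-chromen-4-one | C/C(=C\Cc1c(O[Si](C(C)C)(C(C)C)C(C)C)cc(OCC)c2c1OC=CC2=O)CO[Si](C)(C)C(C)(C)C | intermediate
20 | 8-[(E)-4-(tert-butyldimethylsilyloxy)-3-methylbut-2-enyl]-5-hydroxy-7-(triisopropylsilyloxy)-4H-chromen-4-one | C/C(=C\Cc1c(O[Si](C(C)C)(C(C)C)C(C)C)cc(O)c2c1OC=CC2=O)CO[Si](C)(C)C(C)(C)C | intermediate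
21 | 8-[(E)-4-(tert-butyldimethylsilyloxy)-3-methylbut-2-enyl]-5-(tert-butyldimethylsilyloxy)-7-(triisopropylsilyloxy)-4H-chromen-4-one | C/C(=C\Cc1c(O[Si](C(C)C)(C(C)C)C(C)C)cc(O[Si](C)(C)C(C)(C)C)c2c1OC=CC2=O)CO[Si](C)(C)C(C)(C)C | intermediate
22 | 4-bromobenzene-1,2-diol | Oc1ccc(Br)cc1O | starting material
23 | 4-bromo-1,2-bis(tert-butyldimethylsilyloxy)benzene | CC(C)(C)[Si](C)(C)Oc1ccc(Br)cc1O[Si](C)(C)C(C)(C)C | intermediate
24 | [3,4-bis(tert-butyldimethylsilyloxy)phenyl]lithium | CC(C)(C)[Si](C)(C)Oc1ccc([Li])cc1O[Si](C)(C)C(C)(C)C | intermediate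
25 | [3,4-bis(tert-butyldimethylsilyloxy)phenyl]boronic acid | CC(C)(C)[Si](C)(C)Oc1ccc(B(O)O)cc1O[Si](C)(C)C(C)(C)C | intermediate
26 | (2S)-2-[3,4-bis(tert-butyldimethylsilyloxy)phenyl]-8-[(E)-4-(tert-butyldimethylsilyloxy)-3-methylbut-2-enyl]-5-(tert-butyldimethylsilyloxy)-7-(triisopropylsilyloxy)chroman-4-one | C/C(=C\Cc1c(O[Si](C(C)C)(C(C)C)C(C)C)cc(O[Si](C)(C)C(C)(C)C)c2c1O[C@H](c1ccc(O[Si](C)(C)C(C)(C)C)c(O[Si](C)(C)C(C)(C)C)c1)CC2=O)CO[Si](C)(C)C(C)(C)C | intermediate
27 | licoleafol, (2S)-2-(3,4-dihydroxyphenyl)-5,7-dihydroxy-8-[(E)-4-hydroxy-3-methylbut-2-enyl]chroman-4-one | C/C(=C\Cc1c(O)cc(O)c2c1O[C@H](c1ccc(O)c(O)c1)CC2=O)CO | target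

Total step count: 15. Longest linear sequence: 13 steps (steps 1 to 11, 14 and 15); the boronic acid branch (steps 12 and 13) joins at step 14.

## Least certain steps

**Step 5 (key step).**
- What may go wrong: the donor-stabilised cyclobutenone 9 may open too slowly at temperatures the siloxyalkyne tolerates. The ynol ether could then rearrange by a 1,3-silyl shift to a silylketene, or the vinylketene could be lost to self-reaction. The product phenol can also be acylated by ketene intermediates.
- Fallback, from 3, returning at 14: ring A is bought instead of built. Commercial phloroglucinol is mono-ethylated (EtOH, HCl) to 5-ethoxybenzene-1,3-diol F1, and this is converted (MeOCH2Cl, i-Pr2NEt) into 1-ethoxy-3,5-bis(methoxymethoxy)benzene F2. Directed lithiation (n-BuLi, THF, 0 °C) takes place between the two acetal oxygens. After addition of CuI, allylation with chloride 3 would give 2-[(E)-4-(TBSO)-3-methylbut-2-enyl]-5-ethoxy-1,3-bis(methoxymethoxy)benzene F3. Non-protic acetal cleavage (Me3SiOTf, 2,2'-bipyridyl, then water) should spare the silyl ether and give 2-[(E)-4-(TBSO)-3-methylbut-2-enyl]-5-ethoxybenzene-1,3-diol F4. Its two hydroxyls are equivalent, so mono-silylation (i-Pr3SiCl, imidazole, one equivalent) leads to 14 with only over-silylation to control. The cost is five steps in place of one.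

**Step 10.**
- What may go wrong: ionisation or cleavage of the primary allylic silyl ether by the boron halide, or incomplete removal of the ethyl group at temperatures low enough to avoid that.
- Fallback, from 19, returning at 27: the ethyl ether is carried to the end and removed after all silyl groups are gone. Addition of 25 to 19 under the conditions of step 14 would give (2S)-2-[3,4-bis(TBSO)phenyl]-8-[(E)-4-(TBSO)-3-methylbut-2-enyl]-5-ethoxy-7-(TIPSO)chroman-4-one F5. Buffered desilylation as in step 15 then gives (2S)-5-O-ethyllicoleafol F6. The 5-O-ethyl group is finally cleaved through the magnesium chelate with MgI2·OEt2 in warm THF, the type of dealkylation known for 5-O-alkyl-8-prenylflavanones, to give 27. This exposes C2 to a warm Lewis acid and so accepts a risk of partial racemisation.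

**Step 14.**
- What may go wrong: slow insertion into the electron-rich chromone, so that protodeboronation of the boronic acid outruns arylation; opening of the rhodium enolate to the chalcone, which erodes yield and enantiopurity; or loss of the peri silyl group, after which the substrate binds the metal.
- Fallback, from 21, returning at 26: the aryl group is added without stereocontrol and the stereocentre is secured by resolution. Achiral [Rh(OH)(cod)]2 in aqueous dioxane with 25 would give the racemic flavanone F7. Noyori transfer hydrogenation (RuCl(p-cymene)(TsDPEN) of the configuration that reduces the 2R ketone faster, HCO2H/Et3N) then converts the unwanted enantiomer into the (2R,4R)-cis-flavan-4-ol F8. The 2S ketone 26 is left behind and separated, at the cost of half the material.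

**Step 4.**
- What may go wrong: incomplete oxygen transfer to the acetylide, base-induced isomerisation of the skipped enyne through its doubly activated CH2 group, and hydrolytic loss of the ynol ether on purification.
- Fallback, from 3, returning at 7: the ynolate is made from an ester, not from the alkyne. Alkylation of the lithium enolate of ethyl acetate with chloride 3 (LiN(i-Pr)2, THF, NaI) would give ethyl (E)-6-(TBSO)-5-methylhex-4-enoate F9. Two rounds of LiN(SiMe3)2 and BrCF2CF2Br give ethyl (E)-2,2-dibromo-6-(TBSO)-5-methylhex-4-enoate F10. Treatment with t-BuLi (THF, –78 → 0 °C) then effects double bromine–lithium exchange and loss of ethoxide to give ynolate 7, which is silylated as in step 4 to 8.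

## Further compounds

F1 | step 5 | 5-ethoxybenzene-1,3-diol | CCOc1cc(O)cc(O)c1
F2 | step 5 | 1-ethoxy-3,5-bis(methoxymethoxy)benzene | CCOc1cc(OCOC)cc(OCOC)c1
F3 | step 5 | 2-[(E)-4-(tert-butyldimethylsilyloxy)-3-methylbut-2-enyl]-5-ethoxy-1,3-bis(methoxymethoxy)benzene | C/C(=C\Cc1c(OCOC)cc(OCC)cc1OCOC)CO[Si](C)(C)C(C)(C)C
F4 | step 5 | 2-[(E)-4-(tert-butyldimethylsilyloxy)-3-methylbut-2-enyl]-5-ethoxybenzene-1,3-diol | C/C(=C\Cc1c(O)cc(OCC)cc1O)CO[Si](C)(C)C(C)(C)C
F5 | step 10 | (2S)-2-[3,4-bis(tert-butyldimethylsilyloxy)phenyl]-8-[(E)-4-(tert-butyldimethylsilyloxy)-3-methylbut-2-enyl]-5-ethoxy-7-(triisopropylsilyloxy)chroman-4-one | C/C(=C\Cc1c(O[Si](C(C)C)(C(C)C)C(C)C)cc(OCC)c2c1O[C@H](c1ccc(O[Si](C)(C)C(C)(C)C)c(O[Si](C)(C)C(C)(C)C)c1)CC2=O)CO[Si](C)(C)C(C)(C)C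
F6 | step 10 | (2S)-2-(3,4-dihydroxyphenyl)-5-ethoxy-7-hydroxy-8-[(E)-4-hydroxy-3-methylbut-2-enyl]chroman-4-one (5-O-ethyllicoleafol) | C/C(=C\Cc1c(O)cc(OCC)c2c1O[C@H](c1ccc(O)c(O)c1)CC2=O)CO
F7 | step 14 | racemic 2-[3,4-bis(tert-butyldimethylsilyloxy)phenyl]-8-[(E)-4-(tert-butyldimethylsilyloxy)-3-methylbut-2-enyl]-5-(tert-butyldimethylsilyloxy)-7-(triisopropylsilyloxy)chroman-4-one | C/C(=C\Cc1c(O[Si](C(C)C)(C(C)C)C(C)C)cc(O[Si](C)(C)C(C)(C)C)c2c1OC(c1ccc(O[Si](C)(C)C(C)(C)C)c(O[Si](C)(C)C(C)(C)C)c1)CC2=O)CO[Si](C)(C)C(C)(C)C
F8 | step 14 | (2R,4R)-2-[3,4-bis(tert-butyldimethylsilyloxy)phenyl]-8-[(E)-4-(tert-butyldimethylsilyloxy)-3-methylbut-2-enyl]-5-(tert-butyldimethylsilyloxy)-7-(triisopropylsilyloxy)chroman-4-ol | C/C(=C\Cc1c(O[Si](C(C)C)(C(C)C)C(C)C)cc(O[Si](C)(C)C(C)(C)C)c2c1O[C@@H](c1ccc(O[Si](C)(C)C(C)(C)C)c(O[Si](C)(C)C(C)(C)C)c1)C[C@H]2O)CO[Si](C)(C)C(C)(C)C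
F9 | step 4 | ethyl (E)-6-(tert-butyldimethylsilyloxy)-5-methylhex-4-enoate | CCOC(=O)CC/C=C(\C)CO[Si](C)(C)C(C)(C)C
F10 | step 4 | ethyl (E)-2,2-dibromo-6-(tert-butyldimethylsilyloxy)-5-methylhex-4-enoate | CCOC(=O)C(Br)(Br)C/C=C(\C)CO[Si](C)(C)C(C)(C)C
A1 | alternative 1 | (2S)-2-[3,4-bis(tert-butyldimethylsilyloxy)phenyl]-5,7-bis(tert-butyldimethylsilyloxy)-8-[(E)-4-(tert-butyldimethylsilyloxy)-3-methylbut-2-enyl]chroman-4-one | C/C(=C\Cc1c(O[Si](C)(C)C(C)(C)C)cc(O[Si](C)(C)C(C)(C)C)c2c1O[C@H](c1ccc(O[Si](C)(C)C(C)(C)C)c(O[Si](C)(C)C(C)(C)C)c1)CC2=O)CO[Si](C)(C)C(C)(C)C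
A2 | alternative 1 | racemic 2-[3,4-bis(tert-butyldimethylsilyloxy)phenyl]-5,7-bis(tert-butyldimethylsilyloxy)-8-[(E)-4-(tert-butyldimethylsilyloxy)-3-methylbut-2-enyl]-4-methylidene-4H-1,3-benzodioxine | C/C(=C\Cc1c(O[Si](C)(C)C(C)(C)C)cc(O[Si](C)(C)C(C)(C)C)c2c1OC(c1ccc(O[Si](C)(C)C(C)(C)C)c(O[Si](C)(C)C(C)(C)C)c1)OC2=C)CO[Si](C)(C)C(C)(C)C
A3 | alternative 2 | (2S)-2-[3,4-bis(methoxymethoxy)phenyl]-8-[(E)-4-(tert-butyldiphenylsilyloxy)-3-methylbut-2-enyl]-5,7-bis(methoxymethoxy)chroman-4-one | C/C(=C\Cc1c(OCOC)cc(OCOC)c2c1O[C@H](c1ccc(OCOC)c(OCOC)c1)CC2=O)CO[Si](c1ccccc1)(c1ccccc1)C(C)(C)C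
A4 | alternative 2 | 2-[(E)-4-(tert-butyldiphenylsilyloxy)-3-methylbut-2-enyl]-3,5-bis(methoxymethoxy)-6-(trimethylsilyl)phenyl trifluoromethanesulfonate | C/C(=C\Cc1c(OCOC)cc(OCOC)c([Si](C)(C)C)c1OS(=O)(=O)C(F)(F)F)CO[Si](c1ccccc1)(c1ccccc1)C(C)(C)C
A5 | alternative 2 | methyl (3S)-3-[3,4-bis(methoxymethoxy)phenyl]-3-hydroxypropanoate | COC(=O)C[C@H](O)c1ccc(OCOC)c(OCOC)c1
A6 | alternative 3 | (2S)-2,4-cis-2-[3,4-bis(tert-butyldimethylsilyloxy)phenyl]-5,7-bis(tert-butyldimethylsilyloxy)-8-[(E)-4-(tert-butyldimethylsilyloxy)-3-methylbut-2-enyl]-4-methoxychromane | C/C(=C\Cc1c(O[Si](C)(C)C(C)(C)C)cc(O[Si](C)(C)C(C)(C)C)c2c1O[C@H](c1ccc(O[Si](C)(C)C(C)(C)C)c(O[Si](C)(C)C(C)(C)C)c1)C[C@@H]2OC)CO[Si](C)(C)C(C)(C)C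
A7 | alternative 3 | 3-[(E)-4-(tert-butyldimethylsilyloxy)-3-methylbut-2-enyl]-2-hydroxy-4,6-bis(tert-butyldimethylsilyloxy)benzaldehyde | C/C(=C\Cc1c(O)c(C=O)c(O[Si](C)(C)C(C)(C)C)cc1O[Si](C)(C)C(C)(C)C)CO[Si](C)(C)C(C)(C)C
A8 | alternative 3 | 4-ethenyl-1,2-bis(tert-butyldimethylsilyloxy)benzene | C=Cc1ccc(O[Si](C)(C)C(C)(C)C)c(O[Si](C)(C)C(C)(C)C)c1
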